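The runs were generated by integration for an exercise; noise was put on by code.

At early times the eta run shows how fast coupling goes, and its later readings show what happens to the product.

- eta: left-handed substrate 0.40 M; right-handed substrate 0.40 M; coupling partner 2.2 equiv; racemization catalyst 5 mol%; run made earlier
- flask: left-handed substrate 0.20 M; coupling partner 2.20 equiv; racemization catalyst 5 mol%; right-handed substrate 0.20 M; time 20 h

- eta (time / h: left-handed product / %, right-handed product / %): 0.333: 9, 0; 0.667: 16, 0; 1.50: 33, 5; 4.00: 54, 7

(readings scatter by 2 percentage points)

- coupling partner is single-handed; left-handed substrate and right-handed substrate are mirror images of each other, charged as a racemate, each of them at the stated concentration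
- what was read earlier has a scatter of 2 percentage points, one standard deviation
- an excess is the difference of the two amounts in percent of their sum
- an excess is below zero if the other one leads
- no earlier run changes the charge of racemization catalyst; that part of a forecast is a guess
- the handed part of coupling partner does not stay in what it makes, so the products of the two hands are mirror images too

1. left-handed product and right-handed product together, in percent of the left-handed substrate and right-handed substrate charged together, at 20 h
2. excess of left-handed product over right-handed product in the product at 20 h
3. whether the exchange between left-handed substrate and right-handed substrate keeps pace with the reaction: how far the product's excess at 20 h gets from its value without exchange to its value with instant exchange (above 80% keeps pace, below 20% hardly takes part, else lags behind)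

By 0.667 h in the eta run, 32.0% of the left-handed substrate has coupled, a reading of 0.578 h⁻¹. We assume the rate is first order in coupling partner (pseudo-first-order). The partner's concentration in the flask is half that of eta, so the flask couples at 0.289 h⁻¹.

Without exchange, the flask's yield stays near half the charge. With instant exchange, both substrates drain as one pool while the partner falls with them, which gives 76.8%. The same sum for eta at 4.00 h gives 54.9%, and the readings there add up to more. We therefore expect exchange to keep pace and the yield to lie near the upper value, though the flask's catalyst concentration is a guess.

The excess has its upper bound in eta's last reading, 77.0%. For the lower bound, suppose all right-handed product came from left-handed product. Eta's readings then give the turning rate, right-handed product formed per left-handed product present and per hour: 0.0524 h⁻¹. No concentration enters this rate. Mirror-image products lose excess at twice that rate. The pool lives 6.92 h, so the product's typical age is 13.1 h, and the excess falls to 25.4%. With a scatter of 2 percentage points, eta's readings of right-handed product do not tell turning from direct coupling. The low end therefore stays an assumption, and we commit to it as such.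

The forecast says 80%, 75% and lags behind, reckoning that “every rate halves”.

The flask gives 77.9%, 35.5%, and exchange keeps pace, 97% of the way.

    2 racemization catalyst → spent catalyst (k = 0.0220 M⁻¹ s⁻¹)
    left-handed substrate + racemization catalyst ⇌ right-handed substrate + racemization catalyst, rate k2*[racemization catalyst]*[left-handed substrate] forward; the back reaction follows from the equilibrium constant (k = 0.120 M⁻¹ s⁻¹)
    coupling partner + right-handed substrate → right-handed product (k = 5.80 × 10⁻⁶ M⁻¹ s⁻¹)
    left-handed product ⇌ right-handed product (k = 1.00 × 10⁻⁵ s⁻¹)
    coupling partner + left-handed substrate → left-handed product (k = 2.10 × 10⁻⁴ M⁻¹ s⁻¹)

The flask's excess stands above our lower bound and well below the upper one. On the neighbour with 8.80 equiv of coupling partner, the same reckoning has the pool living 1.73 h. The product is older there, and the same turning rate gives a lower bound of 14.7%. That neighbour reaches a yield of 99.6%, with 62.5% left-handed and 37.1% right-handed product, and its excess is 25.5%.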